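(The rate constants belong to no real substance, and the outcome is calculated.)

Decide before charging whether the extra precatalyst of alder pays, and reckon it by hand in fractions of the substrate charged.

| flask | substrate | partner | precatalyst | added ligand | time |
|---|---|---|---|---|---|
| birch | 0.53 M | 1.10 equiv | 0.5 mol% | 1.7 mM | 8.0 d |
| alder | 0.53 M | 1.10 equiv | 0.65 mol% | 1.7 mM | 8.0 d |

    substrate + free catalyst → free catalyst + open intermediate (k1 = 0.488 M⁻¹ min⁻¹)
    free catalyst + open intermediate ⇌ catalyst intermediate (K2 = 79 M⁻¹, k2 = 2.69 M⁻¹ min⁻¹)
    partner + catalyst intermediate → free catalyst + target (k3 = 0.991 M⁻¹ min⁻¹)
    precatalyst → free catalyst (k4 = 0.00128 min⁻¹)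
    free catalyst + added ligand ⇌ idle complex, settled at all times (K5 = 496 M⁻¹)
    partner → decomposed reagent (k6 = 0.00103 min⁻¹)

* which of these there is most of at the end, counted by the substrate in it, birch (substrate / open intermediate / target)
* which of these there is most of at the end, counted by the substrate in it, alder (substrate / open intermediate / target)
* final amount of the leader among these, as a percentage of the substrate charged, in birch
* final amount of the leader among these, as a percentage of the substrate charged, in alder

Start with the partner. It has a half-life of 0.47 d if it merely decomposes, and the precatalyst opens with a half-life of 0.38 d. Count the partner as working for a window of 0.935 d, by which decomposition by itself leaves a quarter. In that window, split the released catalyst between free catalyst and idle complex, 1 to 0.84. For birch, with 2.65 mM of catalyst, the substrate falls to 61.0%. Hold open intermediate at the ratio of its making to its capture, 11.1%, and freeze target at the remainder, 27.9%.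

Now comes the small thing. For birch, take open intermediate at 31.4%, a third of the way through the remaining substrate. Call free share, 6.67% for birch, the part of the catalyst left as free catalyst once open intermediate and added ligand both sit at balance with it: one over the sum of one, the ligand's 0.84, and 79 M⁻¹ times the open intermediate. The substrate then decays pseudo-first-order, with 0.124 d⁻¹, down to 25.4%. What it loses, open intermediate gains, so birch ends with open intermediate first, at 46.7%.

Repeat for alder: window's end at 52.6% substrate, 9.54% open intermediate and 37.8% target, free share 7.59%, final substrate 14.4%. Alder ends with open intermediate first, at 47.8%. Charge alder for target, then, but expect no new leader.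

The forecast names open intermediate for both flasks, at 46% (38% to 54%) in birch and 47% (37% to 56%) in alder: “open intermediate ends as the leader at a little under half in both runs”.

The simulation gives open intermediate first at 46.4% in birch and 48.1% in alder, with target at 27.2% and 32.1%. Birch's free share of 6.67% stands beside 6.27% free catalyst at 4.00 d. A neighbour of birch charged with 2.1 M of substrate ends with target holding most, 55.0% against 34.3% open intermediate. With that open intermediate, its free share comes to 1.70%, and that flask holds 1.70% of its catalyst as free catalyst.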